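**Retrosynthetic overview**
- Target 10 (meso) comes from the all-cis tetrahydrofuran 8 by cleaving both benzylic C–O bonds (C7–O and C7'–O). This deletes the C7/C7' stereocentres and leaves the cis C8/C8' pair as the meso pair.
- The strategy rests on one feature: the chain C7–C8–C8'–C7', bridged by one oxygen between C7 and C7', is a 2,5-diaryl-3,4-dimethylfuran ring (methyls C9/C9' on ring positions 3 and 4, the two syringyl rings on 2 and 5). Saturating furan 6 from one face gives 8.
- Furan 6 comes from 1,4-diketone 5 by Paal–Knorr closure. Diketone 5 comes from oxidative dimerisation of the enolate of benzyl-protected propiosyringone 3 (C8–C8' bond), and 3 from 1 and 2.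
- Ring order: the furan is the only ring built (step 3). It is saturated in step 4 and opened in step 5. Both arene rings are bought.

Key step: step 4

Assumption: 1-(4-hydroxy-3,5-dimethoxyphenyl)propan-1-one (propiosyringone) is taken as a catalogue compound. Lignan numbering is used: C7/C7' benzylic, C8/C8' methyl-bearing, C9/C9' methyl. Diketone 5 is carried on as its diastereomer mixture, because C8 and C8' become sp2 in the furan.

**Step 1**
Reactants: 1 1-(4-hydroxy-3,5-dimethoxyphenyl)propan-1-one; 2 benzyl bromide
Product: 3 1-(4-benzyloxy-3,5-dimethoxyphenyl)propan-1-one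
Conditions: BnBr (1.2 equiv), K2CO3 (2 equiv), DMF, 60 °C
Reagents that add atoms: benzyl bromide, BrCc1ccccc1
Why: Williamson ether synthesis, in which K2CO3 deprotonates the acidic 2,6-dimethoxyphenol and the phenoxide displaces bromide from the benzylic carbon (SN2) without touching the ketone; no stereocentre is formed.

**Step 2**
Reactants: 3 1-(4-benzyloxy-3,5-dimethoxyphenyl)propan-1-one (two molecules)
Product: 5 1,4-bis(4-benzyloxy-3,5-dimethoxyphenyl)-2,3-dimethylbutane-1,4-dione (racemic plus meso diastereomers), via lithium Z-enolate 4 (not isolated)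
Conditions: LDA (1.05 equiv, commercial solution), THF, −78 °C; then anhydrous CuCl2 (1.1 equiv) in DMF, −78 °C to rt; aq. NH4Cl
Reagents that add atoms: LDA (lithium diisopropylamide), [Li+].CC(C)[N-]C(C)C, which supplies only the lithium of enolate 4; nothing from it remains in 5
Why: Oxidative enolate homocoupling of the Saegusa type, in which kinetic deprotonation gives enolate 4 and divalent copper oxidises it by one electron so that two α-keto carbons join as the C8–C8' bond; the two stereocentres form without control, which does not matter because step 3 flattens both.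

**Step 3**
Reactants: 5 1,4-bis(4-benzyloxy-3,5-dimethoxyphenyl)-2,3-dimethylbutane-1,4-dione
Product: 6 2,5-bis(4-benzyloxy-3,5-dimethoxyphenyl)-3,4-dimethylfuran
Conditions: TsOH·H2O (0.2 equiv), toluene, reflux, Dean–Stark
Reagents that add atoms: none
Why: Paal–Knorr furan synthesis, in which the enol oxygen of one carbonyl attacks the other protonated carbonyl (5-exo-trig) and two dehydrations give the aromatic furan, so both diastereomers of 5 converge on one achiral product; aryl benzyl ethers tolerate catalytic sulfonic acid.

**Step 4**
Reactants: 6 2,5-bis(4-benzyloxy-3,5-dimethoxyphenyl)-3,4-dimethylfuran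
Product: 8 all-cis-2,5-bis(4-hydroxy-3,5-dimethoxyphenyl)-3,4-dimethyltetrahydrofuran (2R,3S,4R,5S; meso), via bisphenol furan 7 (not isolated)
Conditions: H2 (3–4 atm), 10% Pd/C, EtOAc–EtOH, rt
Reagents that add atoms: none
Why: Heterogeneous hydrogenation on Pd: the two aryl benzyl ethers are hydrogenolysed first to give furan 7, which then lies flat on the metal and receives two molecules of H2 by stepwise syn transfer of surface hydrogen to C7, C8, C8' and C7'. The closest known reaction type is the all-cis hydrogenation of 2,5-diaryl-3,4-dialkylfurans over Pd/C or Rh/Al2O3, run together with ordinary O-benzyl hydrogenolysis. No ring is closed and no skeletal bond is made; the furan ring is kept and becomes the tetrahydrofuran ring. The four new stereocentres C7, C8, C8' and C7' are all set by the catalyst face, so both aryl groups and both methyl groups end up on the side away from the metal (2R,3S,4R,5S, meso). The selectivity needed is facial fidelity between the first and the second H2, and the substrate secures it: after the first syn addition the dihydrofuran carries its new aryl and methyl groups on the far face, so that even a molecule that desorbs or isomerises re-binds through the same hydrogen-bearing, less hindered face. The neutral medium holds back cleavage of the benzylic ring C–O bonds, and any product that is cleaved after saturation is merely the material of step 5.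

**Step 5**
Reactants: 8 all-cis-2,5-bis(4-hydroxy-3,5-dimethoxyphenyl)-3,4-dimethyltetrahydrofuran
Product: 10 meso-4,4'-(2,3-dimethylbutane-1,4-diyl)bis(2,6-dimethoxyphenol) (2R,3S; the target), via ring-opened benzylic alcohol 9 (not isolated)
Conditions: H2 (3–4 atm), 10% Pd/C, HClO4 (70%, cat.), AcOH, rt
Reagents that add atoms: none
Why: Acid-assisted benzylic hydrogenolysis, in which protonation of the ring oxygen lets Pd–H cleave the first p-hydroxyaryl-activated C–O bond to alcohol 9 and then the second to CH2; C7 and C7' lose their stereochemistry, while the untouched C8 and C8' keep the cis-derived R,S (meso) relationship.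

**Compound list**
1 | 1-(4-hydroxy-3,5-dimethoxyphenyl)propan-1-one (propiosyringone) | CCC(=O)c1cc(OC)c(O)c(OC)c1 | starting material
2 | benzyl bromide | BrCc1ccccc1 | starting material
3 | 1-(4-benzyloxy-3,5-dimethoxyphenyl)propan-1-one | CCC(=O)c1cc(OC)c(OCc2ccccc2)c(OC)c1 | intermediate
4 | lithium (Z)-1-(4-benzyloxy-3,5-dimethoxyphenyl)prop-1-en-1-olate | [Li+].C/C=C(\[O-])c1cc(OC)c(OCc2ccccc2)c(OC)c1 | intermediate (not isolated)
5 | 1,4-bis(4-benzyloxy-3,5-dimethoxyphenyl)-2,3-dimethylbutane-1,4-dione, mixture of racemic and meso diastereomers | CC(C(=O)c1cc(OC)c(OCc2ccccc2)c(OC)c1)C(C)C(=O)c1cc(OC)c(OCc2ccccc2)c(OC)c1 | intermediate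
6 | 2,5-bis(4-benzyloxy-3,5-dimethoxyphenyl)-3,4-dimethylfuran | Cc1c(C)c(-c2cc(OC)c(OCc3ccccc3)c(OC)c2)oc1-c1cc(OC)c(OCc2ccccc2)c(OC)c1 | intermediate
7 | 2,5-bis(4-hydroxy-3,5-dimethoxyphenyl)-3,4-dimethylfuran | Cc1c(C)c(-c2cc(OC)c(O)c(OC)c2)oc1-c1cc(OC)c(O)c(OC)c1 | intermediate (not isolated)
8 | (2R,3S,4R,5S)-2,5-bis(4-hydroxy-3,5-dimethoxyphenyl)-3,4-dimethyltetrahydrofuran, all-cis, meso | C[C@H]1[C@@H](C)[C@@H](c2cc(OC)c(O)c(OC)c2)O[C@H]1c1cc(OC)c(O)c(OC)c1 | intermediate
9 | 1,4-bis(4-hydroxy-3,5-dimethoxyphenyl)-2,3-dimethylbutan-1-ol, racemic, one enantiomer drawn, C2/C3 in the cis-derived relationship | C[C@H](Cc1cc(OC)c(O)c(OC)c1)[C@@H](C)[C@@H](c1cc(OC)c(O)c(OC)c1)O | intermediate (not isolated)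
10 | meso-(2R,3S)-1,4-bis(4-hydroxy-3,5-dimethoxyphenyl)-2,3-dimethylbutane | COc1cc(C[C@@H](C)[C@@H](C)Cc2cc(OC)c(O)c(OC)c2)cc(OC)c1O | target

**Step count**
Total steps: 5. Longest linear sequence: 5 steps (1 → 3 → 5 → 6 → 8 → 10).

**Steps most likely to fail**

Step 4. Facial fidelity may erode, or a partly saturated ring may be opened by hydrogenolysis of its allylic and benzylic C–O bond before all four hydrogens are in place; either would scramble C8/C8'. The fallback sets the meso pair by diastereomer separation instead. It sets out from 5 and comes back at 10. Diketone 5 is equilibrated with DBU in CH2Cl2, and the meso (2R,3S) diketone F1 is collected by fractional crystallisation or chromatography, the remainder being recycled through the same equilibration. LiAlH4 in THF at 0 °C should reduce both carbonyls to give the 1,4-diol F2, whose carbinol configurations do not matter. Hydrogenolysis of F2 (H2, 10% Pd/C, HClO4 cat., AcOH, rt) should remove both benzylic hydroxyl groups and both O-benzyl groups and deliver 10.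

Step 2. The enolate may be chlorinated at the α-carbon, or the ketone may be recovered after unproductive electron transfer, so that little C8–C8' bond forms. The fallback makes the same bond by polar alkylation. It sets out from 3 and comes back at 5. One portion of 3 is brominated with CuBr2 in EtOAc–CHCl3 at reflux to give the α-bromoketone F3. A second portion of 3 is converted into enolate 4 (LDA, THF, −78 °C) and alkylated with F3 (−78 to 0 °C, SN2 at the secondary α-carbon). This should give 5 as a diastereomer mixture, which is all step 3 needs.

Step 5. Under acid on the metal a benzylic cation may lose the C8 proton to form an alkene that is re-hydrogenated, which would erode the meso relationship; the reaction may also stall after the first C–O cleavage. The fallback is a homogeneous, metal-free ionic hydrogenation. It sets out from 8 and comes back at 10. Et3SiH (excess) with CF3CO2H in CH2Cl2 at −20 to 0 °C should ionise each benzylic C–O bond in turn and trap the p-hydroxybenzyl cation by hydride transfer faster than proton loss, passing through alcohol 9. No compound outside the list is made (F0).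

**Further compounds**
F1 | step 4 | meso-(2R,3S)-1,4-bis(4-benzyloxy-3,5-dimethoxyphenyl)-2,3-dimethylbutane-1,4-dione | C[C@H](C(=O)c1cc(OC)c(OCc2ccccc2)c(OC)c1)[C@@H](C)C(=O)c1cc(OC)c(OCc2ccccc2)c(OC)c1
F2 | step 4 | 1,4-bis(4-benzyloxy-3,5-dimethoxyphenyl)-2,3-dimethylbutane-1,4-diol, (2R,3S)-configured at C2/C3, carbinol centres as a mixture | C[C@H](C(O)c1cc(OC)c(OCc2ccccc2)c(OC)c1)[C@@H](C)C(O)c1cc(OC)c(OCc2ccccc2)c(OC)c1
F3 | step 2 | 1-(4-benzyloxy-3,5-dimethoxyphenyl)-2-bromopropan-1-one, racemic | CC(Br)C(=O)c1cc(OC)c(OCc2ccccc2)c(OC)c1
F0 | step 5 | none | none
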